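- The analyst of the dawn, dusk and midnight runs reports two complexes and not the incoming ligand, so I begin with a quantity that does not need it.

| setting | dawn | dusk | midnight | flask |
|---|---|---|---|---|
| starting complex | 0.38 M | 0.38 M | 0.76 M | 0.38 M |
| incoming ligand | 0.38 M (in portions, 3) | 0.57 M (in portions, 3) | 0.76 M (in portions, 3) | 0.760 M (in portions, 3) |
| remark | run made earlier; portions every 80 min | run made earlier; portions every 80 min | run made earlier; portions every 80 min | the portions of incoming ligand follow each other after 80 min, the first at the start |
| time |  |  |  | 5.0 d |

- dawn (time / d: complex with one exchanged / %, complex with two exchanged / %): 0.333: 7, 0; 0.833: 19, 4; 1.67: 22, 4; 2.50: 27, 6; 4.00: 29, 8; 5.00: 29, 6; 6.00: 30, 7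
- dusk (time / d: complex with one exchanged / %, complex with two exchanged / %): 0.500: 17, 3; 0.833: 23, 2; 1.04: 25, 5; 1.67: 28, 10; 2.50: 32, 9; 4.00: 32, 11; 6.00: 34, 10
- midnight (time / d: complex with one exchanged / %, complex with two exchanged / %): 0.500: 19, 2; 1.67: 28, 5; 3.00: 30, 7; 4.00: 29, 9; 6.00: 24, 3

(each reading ± 1.5 percentage points)

- the complex with one exchanged in the flask at 5.0 d, as a percentage of the starting complex charged
- the complex with two exchanged in the flask at 5.0 d, as a percentage of the starting complex charged
- concentration of incoming ligand at 5.0 d, in M



- If each exchange frees a leaving ligand and both steps stand at balance, both carry the same ratio [incoming ligand]/[leaving ligand], and that ratio cancels when the two balances are divided.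
- Taking the starting complex as what the other two leave, the last dawn reading gives 0.490 and the last dusk reading 0.484. I keep 0.487, with a scatter of 1.5 percentage points on small readings, as the balance quotient: [starting complex] times [complex with two exchanged] over the square of [complex with one exchanged], a disproportionation constant.
- Next link: [complex with one exchanged]/[starting complex] reads 0.476 at dawn and 0.607 at dusk, and a straight line in the charge gives the flask 0.738.
- With the quotient, that makes 49.9% starting complex, 36.8% with one exchanged and 13.2% with two.
- The line is the weak link, since it assumes rest. Midnight's readings of complex with one exchanged go from 30% to 24%, but that drop of 6 points hangs on a single last reading with a scatter of 1.5 points, so I take it as a hint of later change in that run and not as a measured fall.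
- As a hedge on that hint, I commit to a ratio midway between dusk's and the line's, 0.673. That gives the flask 52.8% starting complex, 35.5% with one exchanged, 11.6% with two, and [incoming ligand] under 0.536 M.
- The forecast says 36%, 13% and 0.52 M, adding: “Five days is nearly at the plateau, so I shade slightly lower.” On rest I differ.
- The flask gives 33.9%, 10.5% and 0.0770 M, so the forecast's [incoming ligand] is too high by a factor of 6.75.

    starting complex + incoming ligand ⇌ leaving ligand + complex with one exchanged (K = 1.43, k = 8.12 × 10⁻⁴ /M/min)
    complex with one exchanged + incoming ligand ⇌ leaving ligand + complex with two exchanged (K = 0.710, k = 8.49 × 10⁻⁴ /M/min)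
    2 incoming ligand → self-condensation product (k = 6.92 × 10⁻⁴ /M/min)

- At 5.0 d the flask has not come to rest: its slowest mode has a half-life of 5.82 d, longer than the time run.
- Its balance quotient then stands at 0.509. The neighbour flask with 1.5 M of starting complex holds 21.5% and 3.03%, a quotient of 0.493.
- Ten times as long, at 50.0 d, the flask has 0.311 M of self-condensation product, up from 0.237 M, and [incoming ligand] 0.0234 M. Its complexes are down to 23.1% and 3.56%, with the quotient at 0.490.

The runs come from a simulation for substances that don't exist; noise was put on by code.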